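## Retrosynthetic overview

1. The γ-ylidene butenolide comes from a ring-fused furan (singlet-oxygen oxidation, then dehydration); the bicyclic ring forces the 5E geometry, and the C1 hemiketal is carried as a methyl ketal until the last step.
2. The bridging tetrahydrofuran ketal comes from a transannular gold-catalysed addition of the C4 hydroxyl to a ring alkyne (C1≡C2).
3. The ten-membered ring is closed at C7–C8 by a Nozaki–Hiyama–Kishi reaction (3-iodofuran + aldehyde); C8 is then set by a ketoreductase, the C13/C8 hydroxyls are told apart by a lipase, and the side chain is attached by Yamaguchi esterification.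
4. The open chain comes from an iodofuran epoxide and an alkyne (epoxide alkynylation, C2–C3); the iodofuran comes from iodocyclization of an alkyne triol (acetylide + protected dihydroxyacetone).
5. C4 and C2' both come from (R)-2-methylglycidol (Sharpless epoxidation of methallyl alcohol), and C10 from Ru–BINAP hydrogenation of α-methylene-γ-butyrolactone. Ring order: furan, ten-membered carbocycle, bridging tetrahydrofuran ketal, butenolide (from the furan).

Assumption: atoms are numbered as in the hirsutinolides (C1 hemiketal carbon; C4 carbinol carbon with methyl C15; C5=C6; butenolide C6–O–C12(=O)–C11=C7 with C13 on C11; C8 acyloxy carbon; C10 with methyl C14); Ru(OAc)2[(S)-BINAP] is taken to give the (R)-lactone 16 (otherwise the (R)-BINAP complex is used); the ketoreductase and the lipase are picked from commercial panels.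

## Route

Step 1
Reactants: 1 2-methylprop-2-en-1-ol
Product: 2 (R)-2-methylglycidol
Conditions: Ti(OiPr)4 (5 mol%), (2S,3S)-(−)-diisopropyl tartrate (6 mol%), tBuOOH, 4 Å MS, CH2Cl2, −20 °C
Reagents that add atoms: tert-butyl hydroperoxide, CC(C)(C)OO
Why: Sharpless asymmetric epoxidation; the titanium–tartrate catalyst delivers oxygen to one enantiotopic face of the allylic alcohol, and the (−)-tartrate gives the (R)-epoxide that later supplies both C4 and C2' (about 94% ee).

Step 2
Reactants: 2 (R)-2-methylglycidol
Product: 3 (2S)-2-methylpent-4-yne-1,2-diol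
Conditions: LiC≡CH·H2NCH2CH2NH2 (3 equiv), DMSO, 15 °C → rt; then H2O
Reagents that add atoms: lithium acetylide–ethylenediamine complex, [Li]C#C.NCCN
Why: SN2 epoxide opening by acetylide at the unhindered CH2 terminus forms C5–C6 and leaves the quaternary center untouched (Payne rearrangement would need SN2 attack at the tertiary carbon and does not compete).

Step 3
Reactants: 3 (2S)-2-methylpent-4-yne-1,2-diol
Product: 4 (4S)-2,2,4-trimethyl-4-(prop-2-yn-1-yl)-1,3-dioxolane
Conditions: Me2C(OMe)2, PPTS (cat.), CH2Cl2, rt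
Reagents that add atoms: 2,2-dimethoxypropane, COC(C)(C)OC
Why: Acid-catalysed transketalization ties up the 1,2-diol as a five-membered acetonide, so that the tertiary hydroxyl cannot compete in the later iodocyclization.

Step 4
Reactants: 4 (4S)-2,2,4-trimethyl-4-(prop-2-yn-1-yl)-1,3-dioxolane; 5 1,3-bis[(tert-butyldimethylsilyl)oxy]propan-2-one
Product: 7 bis-silylated alkynyl carbinol, via lithium acetylide 6 (not isolated)
Conditions: 4, nBuLi, THF, −78 °C; then 5, −78 → 0 °C; H2O
Reagents that add atoms: none
Why: 1,2-Addition of the lithium acetylide to the symmetric ketone forms C7–C11; the carbinol carbon carries two identical CH2OSi arms, so no stereocenter arises.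

Step 5
Reactants: 7 bis-silylated alkynyl carbinol
Product: 8 alkyne triol
Conditions: TBAF, THF, 0 °C → rt
Reagents that add atoms: none
Why: Fluoride-driven Si–O cleavage frees both primary hydroxyls; the acetonide is inert to fluoride.

Step 6
Reactants: 8 alkyne triol
Product: 10 3-iodofuran alcohol, via iododihydrofuranol 9 (not isolated)
Conditions: I2 (3 equiv), NaHCO3 (3 equiv), MeCN, 0 °C → rt; aq. Na2S2O3
Reagents that add atoms: iodine, I-I
Why: Iodonium-triggered 5-endo-dig cyclization of the 3-alkyne-1,2-diol followed by loss of water aromatizes to the β-iodofuran (iodocyclization); either CH2OH arm can attack and both give the same product.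

Step 7
Reactants: 10 3-iodofuran alcohol
Product: 11 TBDPS ether of 10
Conditions: TBDPSCl, imidazole, DMF, rt
Reagents that add atoms: tert-butyl(chloro)diphenylsilane, CC(C)(C)[Si](Cl)(c1ccccc1)c1ccccc1
Why: Silylation of the only free hydroxyl (C13–OH) with a group that survives acid, base and organolithium reagents.

Step 8
Reactants: 11 TBDPS ether of 10
Product: 12 iodofuran 1,2-diol
Conditions: AcOH/H2O (4:1), 45 °C
Reagents that add atoms: none
Why: Acetal hydrolysis under weak aqueous acid releases the C3/C4 diol, while the primary TBDPS ether and the iodofuran are stable.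

Step 9
Reactants: 12 iodofuran 1,2-diol
Product: 14 iodofuran epoxide, via monotosylate 13 (not isolated)
Conditions: NaH (2.2 equiv), N-tosylimidazole (1.05 equiv), THF, 0 °C → rt
Reagents that add atoms: none
Why: Selective sulfonylation of the primary alkoxide and intramolecular Williamson closure by the tertiary alkoxide give the 2,2-disubstituted epoxide; no bond to C4 is broken, so its configuration is kept.

Step 10
Reactants: 15 α-methylene-γ-butyrolactone
Product: 16 (3R)-3-methyloxolan-2-one
Conditions: H2 (50 bar), Ru(OAc)2[(S)-BINAP] (0.5 mol%), CH2Cl2, 50 °C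
Reagents that add atoms: none
Why: Noyori-type asymmetric hydrogenation; the chiral ruthenium–BINAP hydride distinguishes the two faces of the exocyclic enoate and sets the future C10 center (about 95% ee).

Step 11
Reactants: 16 (3R)-3-methyloxolan-2-one
Product: 17 (3R)-3-methyloxolan-2-ol
Conditions: iBu2AlH (1.05 equiv), CH2Cl2, −78 °C; aq. KNaC4H4O6
Reagents that add atoms: none
Why: Partial hydride reduction of the lactone stops at the lactol because the tetrahedral aluminate is stable at −78 °C.

Step 12
Reactants: 17 (3R)-3-methyloxolan-2-ol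
Product: 18 (3R)-3-methylpent-4-yn-1-ol
Conditions: MeC(O)C(N2)P(O)(OMe)2, K2CO3, MeOH, 0 °C → rt
Reagents that add atoms: dimethyl (1-diazo-2-oxopropyl)phosphonate, CC(=O)C(=[N+]=[N-])P(=O)(OC)OC
Why: Seyferth–Gilbert homologation in the Ohira–Bestmann variant turns the masked aldehyde into the terminal alkyne (C1≡C2) with weak base at low temperature, which keeps the α-methyl center.

Step 13
Reactants: 18 (3R)-3-methylpent-4-yn-1-ol
Product: 19 TBS ether of 18
Conditions: TBSCl, imidazole, CH2Cl2, rt
Reagents that add atoms: tert-butyl(chloro)dimethylsilane, CC(C)(C)[Si](C)(C)Cl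
Why: Silylation of the primary alcohol; a free C8 hydroxyl would quench the acetylide in step 14.

Step 14
Reactants: 14 iodofuran epoxide; 19 TBS ether of 18
Product: 21 homopropargylic tertiary alcohol, via lithium acetylide 20 (not isolated)
Conditions: 19 (1.5 equiv), nBuLi, THF, −78 °C; BF3·OEt2; then 14, −78 °C; H2O
Reagents that add atoms: none
Why: Yamaguchi–Hirao alkynylation; the BF3-activated epoxide is opened at its CH2 terminus by the alkynyl nucleophile (SN2), forming C2–C3 without touching C4 or C10, and the about 5% of minor diastereomer from the two fragments is removed here by chromatography.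

Step 15
Reactants: 21 homopropargylic tertiary alcohol
Product: 22 iodofuran alkyne diol
Conditions: PPTS (0.2 equiv), MeOH, rt
Reagents that add atoms: none
Why: Acid-catalysed methanolysis removes the primary TBS ether much faster than the bulkier TBDPS ether (selective desilylation).

Step 16
Reactants: 22 iodofuran alkyne diol
Product: 23 iodofuran alkynyl aldehyde
Conditions: Dess–Martin periodinane, NaHCO3, CH2Cl2, 0 °C → rt
Reagents that add atoms: none
Why: Dess–Martin oxidation of the primary alcohol; the tertiary alcohol cannot be oxidized and the aldehyde has no α-stereocenter to lose.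

Step 17
Reactants: 23 iodofuran alkynyl aldehyde
Product: 24 macrocyclic furyl carbinol
Conditions: CrCl2 (10 equiv), NiCl2 (5 mol%), DMSO/THF (3:1), 3 mM, slow addition, rt
Reagents that add atoms: none
Why: Nozaki–Hiyama–Kishi macrocyclization; zerovalent nickel inserts into the carbon–iodine bond, transmetalation gives an arylchromium species that adds chemoselectively to the aldehyde and closes the ten-membered ring, with C8 formed as an epimer mixture that step 18 erases.

Step 18
Reactants: 24 macrocyclic furyl carbinol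
Product: 25 macrocyclic furyl ketone
Conditions: Dess–Martin periodinane, NaHCO3, CH2Cl2, 0 °C → rt
Reagents that add atoms: none
Why: Dess–Martin oxidation of the furyl carbinol removes the uncontrolled C8 center; C10 is β to the new ketone and cannot epimerize by enolization.

Step 19
Reactants: 25 macrocyclic furyl ketone
Product: 26 macrocyclic keto diol
Conditions: TBAF, AcOH, THF, 0 °C → rt
Reagents that add atoms: none
Why: Buffered fluoride desilylation frees C13–OH and gives a smaller, more polar substrate for the enzymatic steps.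

Step 20
Reactants: 26 macrocyclic keto diol
Product: 27 macrocyclic triol
Conditions: ketoreductase (NADPH-dependent, (S)-selective), NADP+ (cat.), iPrOH (10% v/v), phosphate buffer pH 7.0, DMSO (5% v/v), 30 °C
Reagents that add atoms: none
Why: Ketoreductase-catalysed asymmetric reduction; the enzyme delivers the NADPH hydride (recycled by isopropanol) to the Re face of the furyl ketone and sets C8 as (S) under catalyst control, independent of the ring conformation.

Step 21
Reactants: 27 macrocyclic triol
Product: 28 C13 monoacetate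
Conditions: lipase (Candida antarctica lipase B, immobilized), vinyl acetate (3 equiv), MTBE/THF, 25 °C
Reagents that add atoms: vinyl acetate, CC(=O)OC=C
Why: Lipase-catalysed irreversible transesterification acylates only the primary C13 hydroxyl; the tertiary C4–OH is inert and the (S)-configured secondary C8–OH is the slow-reacting enantiomer type for this lipase (Kazlauskas rule).

Step 22
Reactants: 2 (R)-2-methylglycidol
Product: 29 (2R)-3-chloro-2-methylpropane-1,2-diol
Conditions: LiCl, AcOH, THF, rt
Reagents that add atoms: lithium chloride, [Li+].[Cl-]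
Why: Regioselective halohydrin formation; chloride opens the protonated epoxide in an SN2 fashion at the CH2 terminus, so the tertiary center keeps its configuration.

Step 23
Reactants: 29 (2R)-3-chloro-2-methylpropane-1,2-diol
Product: 31 (2R)-3-chloro-2-hydroxy-2-methylpropanoic acid, via hydroxy aldehyde 30 (not isolated)
Conditions: TEMPO (cat.), NaOCl (cat.), NaClO2, MeCN/phosphate buffer pH 6.7, 35 °C
Reagents that add atoms: sodium chlorite, [Na+].[O-]Cl=O
Why: Anelli–Zhao oxidation; the oxoammonium salt oxidizes the primary alcohol to the aldehyde and chlorite takes it on to the acid at pH 6.7, where the chlorohydrin does not close to an epoxide.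

Step 24
Reactants: 31 (2R)-3-chloro-2-hydroxy-2-methylpropanoic acid
Product: 33 (2R)-3-chloro-2-methyl-2-[(triethylsilyl)oxy]propanoic acid, via bis-silyl compound 32 (not isolated)
Conditions: Et3SiOTf (2.3 equiv), 2,6-lutidine, CH2Cl2, 0 °C; then THF/H2O/AcOH, rt
Reagents that add atoms: triethylsilyl trifluoromethanesulfonate, CC[Si](CC)(CC)OS(=O)(=O)C(F)(F)F
Why: Bis-silylation followed by selective hydrolysis of the labile silyl ester leaves the tertiary hydroxyl masked as its TES ether, which prevents self-acylation in step 25.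

Step 25
Reactants: 28 C13 monoacetate; 33 (2R)-3-chloro-2-methyl-2-[(triethylsilyl)oxy]propanoic acid
Product: 35 C8 ester, via mixed anhydride 34 (not isolated)
Conditions: 33 (1.5 equiv), 2,4,6-Cl3C6H2COCl, Et3N, THF, rt; then 28, DMAP, toluene, rt → 40 °C
Reagents that add atoms: none
Why: Yamaguchi esterification; DMAP attacks the mixed anhydride at the less hindered carbonyl and the acylpyridinium acylates the secondary C8 hydroxyl, the tertiary C4–OH being too hindered to react.

Step 26
Reactants: 35 C8 ester
Product: 37 bridged methyl ketal, via bridgehead enol ether 36 (not isolated)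
Conditions: Ph3PAuNTf2 (5 mol%), MeOH/CH2Cl2 (1:4), rt
Reagents that add atoms: methanol, CO
Why: Gold-catalysed alkyne hydroalkoxylation; monovalent gold activates the ring alkyne for transannular 5-endo-dig attack of the C4 hydroxyl on C1 and methanol adds to the enol ether, the C1 configuration being dictated by the bridge (the C5 and C10 arms must be cis on the new tetrahydrofuran).

Step 27
Reactants: 37 bridged methyl ketal
Product: 39 γ-hydroxybutenolide, via endoperoxide 38 (not isolated)
Conditions: O2, hν (visible), rose bengal (cat.), iPr2NEt, CH2Cl2, −78 °C → rt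
Reagents that add atoms: dioxygen, O=O
Why: [4+2] photooxygenation of the furan with singlet oxygen, then base-induced (Kornblum–DeLaMare-type) opening of the endoperoxide at its only C–H (C12), puts the carbonyl at C12 and a hydroxyl at C6; the new C6 center is removed in step 28.

Step 28
Reactants: 39 γ-hydroxybutenolide
Product: 41 protected (5E)-ylidene butenolide, via lactol mesylate 40 (not isolated)
Conditions: MsCl, Et3N, CH2Cl2, −20 → 0 °C
Reagents that add atoms: none
Why: Dehydration by mesylation of the lactol hydroxyl and elimination toward C5, the only neighbour that carries hydrogen; the bicyclic ring allows only the ring-cis (5E) enol lactone.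

Step 29
Reactants: 41 protected (5E)-ylidene butenolide
Product: 42 CNP0414417.3
Conditions: 48% aq. HF/MeCN (1:19), 0 °C → rt
Reagents that add atoms: water, O
Why: Global deprotection; Si–F cleavage removes the TES ether and acid-catalysed ketal hydrolysis exchanges OMe for OH at C1, whose configuration is again fixed by the bridge.

## Compound list

1 | 2-methylprop-2-en-1-ol (methallyl alcohol) | C=C(C)CO | starting material
2 | [(2R)-2-methyloxiran-2-yl]methanol, (R)-2-methylglycidol | C[C@@]1(CO)CO1 | intermediate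
3 | (2S)-2-methylpent-4-yne-1,2-diol | C#CC[C@@](O)(C)CO | intermediate
4 | (4S)-2,2,4-trimethyl-4-(prop-2-yn-1-yl)-1,3-dioxolane | C#CC[C@@]1(C)COC(C)(C)O1 | intermediate
5 | 1,3-bis[(tert-butyldimethylsilyl)oxy]propan-2-one | CC(C)(C)[Si](C)(C)OCC(=O)CO[Si](C)(C)C(C)(C)C | starting material
6 | lithium acetylide of 4 (lithiated at the alkyne terminus) | [Li]C#CC[C@@]1(C)COC(C)(C)O1 | intermediate
7 | 1-[(tert-butyldimethylsilyl)oxy]-2-{[(tert-butyldimethylsilyl)oxy]methyl}-5-[(4S)-2,2,4-trimethyl-1,3-dioxolan-4-yl]pent-3-yn-2-ol | CC(C)(C)[Si](C)(C)OCC(O)(CO[Si](C)(C)C(C)(C)C)C#CC[C@@]1(C)COC(C)(C)O1 | intermediate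
8 | 2-(hydroxymethyl)-5-[(4S)-2,2,4-trimethyl-1,3-dioxolan-4-yl]pent-3-yne-1,2-diol | OCC(O)(CO)C#CC[C@@]1(C)COC(C)(C)O1 | intermediate
9 | 3-(hydroxymethyl)-4-iodo-5-{[(4S)-2,2,4-trimethyl-1,3-dioxolan-4-yl]methyl}-2,3-dihydrofuran-3-ol (C3 epimers) | OCC1(O)COC(C[C@@]2(C)COC(C)(C)O2)=C1I | intermediate
10 | (4-iodo-5-{[(4S)-2,2,4-trimethyl-1,3-dioxolan-4-yl]methyl}furan-3-yl)methanol | OCc1coc(C[C@@]2(C)COC(C)(C)O2)c1I | intermediate
11 | tert-butyl[(4-iodo-5-{[(4S)-2,2,4-trimethyl-1,3-dioxolan-4-yl]methyl}furan-3-yl)methoxy]diphenylsilane | CC(C)(C)[Si](c1ccccc1)(c1ccccc1)OCc1coc(C[C@@]2(C)COC(C)(C)O2)c1I | intermediate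
12 | (2S)-3-[4-({[tert-butyl(diphenyl)silyl]oxy}methyl)-3-iodofuran-2-yl]-2-methylpropane-1,2-diol | CC(C)(C)[Si](c1ccccc1)(c1ccccc1)OCc1coc(C[C@@](O)(C)CO)c1I | intermediate
13 | primary 4-methylbenzenesulfonate of 12 | CC(C)(C)[Si](c1ccccc1)(c1ccccc1)OCc1coc(C[C@@](O)(C)COS(=O)(=O)c2ccc(C)cc2)c1I | intermediate
14 | (2S)-2-{[4-({[tert-butyl(diphenyl)silyl]oxy}methyl)-3-iodofuran-2-yl]methyl}-2-methyloxirane | CC(C)(C)[Si](c1ccccc1)(c1ccccc1)OCc1coc(C[C@@]2(C)CO2)c1I | intermediate
15 | 3-methylideneoxolan-2-one (α-methylene-γ-butyrolactone) | C=C1CCOC1=O | starting material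
16 | (3R)-3-methyloxolan-2-one | C[C@@H]1CCOC1=O | intermediate
17 | (3R)-3-methyloxolan-2-ol (anomers) | C[C@@H]1CCOC1O | intermediate
18 | (3R)-3-methylpent-4-yn-1-ol | C#C[C@H](C)CCO | intermediate
19 | tert-butyldimethyl{[(3R)-3-methylpent-4-yn-1-yl]oxy}silane | C#C[C@H](C)CCO[Si](C)(C)C(C)(C)C | intermediate
20 | lithium acetylide of 19 | [Li]C#C[C@H](C)CCO[Si](C)(C)C(C)(C)C | intermediate
21 | (2R,6R)-1-[4-({[tert-butyl(diphenyl)silyl]oxy}methyl)-3-iodofuran-2-yl]-8-[(tert-butyldimethylsilyl)oxy]-2,6-dimethyloct-4-yn-2-ol | CC(C)(C)[Si](c1ccccc1)(c1ccccc1)OCc1coc(C[C@@](O)(C)CC#C[C@H](C)CCO[Si](C)(C)C(C)(C)C)c1I | intermediate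
22 | (3R,7R)-8-[4-({[tert-butyl(diphenyl)silyl]oxy}methyl)-3-iodofuran-2-yl]-3,7-dimethyloct-4-yne-1,7-diol | CC(C)(C)[Si](c1ccccc1)(c1ccccc1)OCc1coc(C[C@@](O)(C)CC#C[C@H](C)CCO)c1I | intermediate
23 | (3R,7R)-8-[4-({[tert-butyl(diphenyl)silyl]oxy}methyl)-3-iodofuran-2-yl]-7-hydroxy-3,7-dimethyloct-4-ynal | CC(C)(C)[Si](c1ccccc1)(c1ccccc1)OCc1coc(C[C@@](O)(C)CC#C[C@H](C)CC=O)c1I | intermediate
24 | macrocyclic furyl carbinol: furan (C6=C7, C11, C12) fused to the ten-membered ring C1–C10 with ring alkyne C1≡C2; (4R)-4-hydroxy-4-methyl, (10R)-10-methyl, 8-hydroxy (epimers), C13–OTBDPS | CC(C)(C)[Si](c1ccccc1)(c1ccccc1)OCc1c2c(C[C@@](O)(C)CC#C[C@H](C)CC2O)oc1 | intermediate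
25 | macrocyclic furyl ketone: as 24 with C8=O; (4R,10R) | CC(C)(C)[Si](c1ccccc1)(c1ccccc1)OCc1c2c(C[C@@](O)(C)CC#C[C@H](C)CC2=O)oc1 | intermediate
26 | macrocyclic keto diol: as 25 with free C13–OH; (4R,10R) | OCc1c2c(C[C@@](O)(C)CC#C[C@H](C)CC2=O)oc1 | intermediate
27 | macrocyclic triol: (4R,8S,10R)-4,8-dihydroxy, C13–OH, ring alkyne C1≡C2 | OCc1c2c(C[C@@](O)(C)CC#C[C@H](C)C[C@@H]2O)oc1 | intermediate
28 | C13 monoacetate of 27; (4R,8S,10R) | CC(=O)OCc1c2c(C[C@@](O)(C)CC#C[C@H](C)C[C@@H]2O)oc1 | intermediate
29 | (2R)-3-chloro-2-methylpropane-1,2-diol | OC[C@@](C)(O)CCl | intermediate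
30 | (2R)-3-chloro-2-hydroxy-2-methylpropanal | O=C[C@@](C)(O)CCl | intermediate
31 | (2R)-3-chloro-2-hydroxy-2-methylpropanoic acid | OC(=O)[C@@](C)(O)CCl | intermediate
32 | triethylsilyl (2R)-3-chloro-2-methyl-2-[(triethylsilyl)oxy]propanoate | CC[Si](CC)(CC)OC(=O)[C@@](C)(O[Si](CC)(CC)CC)CCl | intermediate
33 | (2R)-3-chloro-2-methyl-2-[(triethylsilyl)oxy]propanoic acid | OC(=O)[C@@](C)(O[Si](CC)(CC)CC)CCl | intermediate
34 | mixed anhydride of 33 and 2,4,6-trichlorobenzoic acid | Clc1cc(Cl)c(C(=O)OC(=O)[C@@](C)(O[Si](CC)(CC)CC)CCl)c(Cl)c1 | intermediate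
35 | C8 ester: 28 acylated at O8 by 33; (4R,8S,10R,2'R); ring alkyne, free C4–OH | CC(=O)OCc1c2c(C[C@@](O)(C)CC#C[C@H](C)C[C@@H]2OC(=O)[C@@](C)(O[Si](CC)(CC)CC)CCl)oc1 | intermediate
36 | bridgehead enol ether: 1,4-epoxy bridge with C1=C2 double bond; furan intact; (4R,8S,10R,2'R) | CC(=O)OCc1c2c(C[C@@]3(C)CC=C(O3)[C@H](C)C[C@@H]2OC(=O)[C@@](C)(O[Si](CC)(CC)CC)CCl)oc1 | intermediate
37 | bridged methyl ketal: (1S,4R,8S,10R,2'R)-1,4-epoxy-1-methoxy furan macrocycle with 13-OAc and 8-O-acyl (OTES) | CC(=O)OCc1c2c(C[C@@]3(C)CC[C@](OC)(O3)[C@H](C)C[C@@H]2OC(=O)[C@@](C)(O[Si](CC)(CC)CC)CCl)oc1 | intermediate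
38 | furan endoperoxide of 37 (O–O bridge between C6 and C12) | CC(=O)OCC1=C2C3(OOC1O3)C[C@@]4(C)CC[C@](OC)(O4)[C@H](C)C[C@@H]2OC(=O)[C@@](C)(O[Si](CC)(CC)CC)CCl | intermediate
39 | γ-hydroxybutenolide: 6-hydroxy-7(11)-en-6,12-olide, 1-OMe ketal, 13-OAc, 8-O-acyl (OTES); (1S,4R,8S,10R,2'R), C6 epimers | CC(=O)OCC1=C2C(O)(C[C@@]3(C)CC[C@](OC)(O3)[C@H](C)C[C@@H]2OC(=O)[C@@](C)(O[Si](CC)(CC)CC)CCl)OC1=O | intermediate
40 | C6 methanesulfonate of 39 | CC(=O)OCC1=C2C(OS(C)(=O)=O)(C[C@@]3(C)CC[C@](OC)(O3)[C@H](C)C[C@@H]2OC(=O)[C@@](C)(O[Si](CC)(CC)CC)CCl)OC1=O | intermediate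
41 | protected target: (1S,4R,5E,8S,10R,2'R)-1-O-methyl, 2'-O-triethylsilyl derivative of 42 | CC(=O)OCC1=C2/C(=C\[C@@]3(C)CC[C@](OC)(O3)[C@H](C)C[C@@H]2OC(=O)[C@@](C)(O[Si](CC)(CC)CC)CCl)OC1=O | intermediate
42 | CNP0414417.3: (1S,4R,5E,8S,10R)-13-acetoxy-1-hydroxy-1,4-epoxygermacra-5,7(11)-dien-6,12-olide 8-[(2R)-3-chloro-2-hydroxy-2-methylpropanoate] | CC(=O)OCC1=C2/C(=C\[C@@]3(C)CC[C@](O)(O3)[C@H](C)C[C@@H]2OC(=O)[C@@](C)(O)CCl)OC1=O | target

## Step count and weak points

Total: 29 steps. Longest linear sequence: 22 steps (steps 1–9, 14–21, 25–29). The three steps most likely to fail are 17, 20 and 26.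

Step 17 (ring closure). The 3-iodofuran is flanked by two substituents and the product is a strained ten-membered cycloalkyne, so the arylchromium addition may be slow. The fallback makes the same C7–C8 bond as a ketone by an anionic (Parham-type) cyclization. It sets out from diol 22: TEMPO/PhI(OAc)2 in MeCN–H2O oxidizes the primary alcohol to the carboxylic acid F1, and EDC·HCl/HOBt/MeNHOMe·HCl/iPr2NEt converts it into the Weinreb amide F2. After deprotonation of the tertiary hydroxyl with MeLi, iodine–lithium exchange with tBuLi (THF, −100 °C, 5 mM) lets the furyllithium attack the amide intramolecularly. Collapse of the chelate on work-up gives ketone 25, where the route continues; steps 16 to 18 are not needed.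

Step 20 (enzymatic reduction). No ketoreductase of the panel may accept the rigid macrocyclic ketone. The fallback replaces the biocatalyst by a chemical catalyst that also works under reagent control: Corey–Bakshi–Shibata reduction with (R)-2-methyl-CBS-oxazaborolidine (0.2 equiv) and excess BH3·SMe2 in THF at −30 °C, in which the furyl group acts as the large substituent and the (S)-carbinol results. It sets out from 26 and lands directly on 27; it makes no new compound (F0).

Step 26 (transannular ketalization). The electron-rich furan, three atoms away from the alkyne, can compete with the hydroxyl for the gold-activated triple bond. The fallback removes the furan first by changing the order of events. It sets out from 35: the photooxygenation of step 27 (O2, hν, rose bengal, iPr2NEt, CH2Cl2, −78 °C) is run on the alkyne and gives the alkynyl γ-hydroxybutenolide F3. The alkyne can then be activated more forcefully (Ph3PAuNTf2 or PtCl2, MeOH/CH2Cl2, up to 50 °C), and the transannular ketalization delivers 39, where the route continues with step 28.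

Further compounds
F1 | step 17 | (3R,7R)-8-[4-({[tert-butyl(diphenyl)silyl]oxy}methyl)-3-iodofuran-2-yl]-7-hydroxy-3,7-dimethyloct-4-ynoic acid | CC(C)(C)[Si](c1ccccc1)(c1ccccc1)OCc1coc(C[C@@](O)(C)CC#C[C@H](C)CC(O)=O)c1I
F2 | step 17 | N-methoxy-N-methylamide (Weinreb amide) of F1 | CC(C)(C)[Si](c1ccccc1)(c1ccccc1)OCc1coc(C[C@@](O)(C)CC#C[C@H](C)CC(=O)N(C)OC)c1I
F0 | step 20 | none | none
F3 | step 26 | alkynyl γ-hydroxybutenolide: 35 with the furan oxidized to the 6-hydroxy-7(11)-en-6,12-olide, ring alkyne and C4–OH intact | CC(=O)OCC1=C2C(O)(C[C@@](O)(C)CC#C[C@H](C)C[C@@H]2OC(=O)[C@@](C)(O[Si](CC)(CC)CC)CCl)OC1=O
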